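Inverse molar per second is the unit of an exchange rate constant, so a concentration and a time turn it into a pure number. The flasks below differ in how much incoming ligand the complex meets, and for how long.

| flask | starting complex | incoming ligand | time | remark |
|---|---|---|---|---|
| dusk | 0.10 M | 2.50 equiv (fed, over 1.60 min) | 2.0 min | all but incoming ligand at the start; incoming ligand goes in evenly over 1.60 min, the run ends at 2.0 min |
| autumn | 0.10 M | 2.50 equiv |  | one stirred flow tank at steady state, fed with the mixture as stated, mean residence time 2.0 min |
| spring | 0.10 M (fed, over 1.60 min) | 2.50 equiv | 2.0 min | all but starting complex at the start; starting complex goes in evenly over 1.60 min, the run ends at 2.0 min |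
| noon | 0.10 M | 2.50 equiv | 2.0 min | a closed flask charged with all of it at once and left for 2.0 min |

    starting complex + incoming ligand ⇌ leaving ligand + complex with one exchanged (K1 = 33.2, k1 = 0.159 M⁻¹ s⁻¹)
    complex with one exchanged + incoming ligand ⇌ leaving ligand + complex with two exchanged (K2 = 0.401, k2 = 0.0388 M⁻¹ s⁻¹)
    starting complex ⇌ dormant form (K3 = 0.856, k3 = 0.0381 s⁻¹)

- the set-up with the highest amount of complex with two exchanged at the outlet or at the end, in percent of the starting complex put in ("none" if the first two lie within 2 percentage points) (dusk / autumn / spring / noon / none)
- amount of complex with two exchanged at the outlet or at the end, in percent of the starting complex put in, dusk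
- amount of complex with two exchanged at the outlet or at the end, in percent of the starting complex put in, autumn
- amount of complex with two exchanged at the outlet or at the end, in percent of the starting complex put in, spring
- amount of complex with two exchanged at the outlet or at the end, in percent of the starting complex put in, noon

- the stated concentrations are those of everything mixed, before any reaction; amounts are the same in each set-up
- the feed brings no volume worth counting
- run time (dusk): 2.0 min

With ligand as charged in noon, the forward half-life of starting complex by the first exchange is 0.29 min, and that of complex with one exchanged by the second is 1.2 min. By these forward rates the second exchange is slower, so I reckon on it. In noon, its rate constant 0.0388 M⁻¹ s⁻¹ times the charged ligand 0.250 M times 2.0 min gives 1.16. In dusk the ligand goes in evenly over 1.60 min. Counting that ramp at its midpoint, and ignoring consumption, the mean ligand is the fraction 0.600 of the charge. In spring the ligand is all present, but the average portion of complex spends that same fraction of the run in the flask. So the exposure number N, a Damköhler number for the second exchange, which is rate constant times mean ligand met times run time, is 0.698 for both dosed flasks. It counts the lifetimes of the second exchange that the average complex has had. I commit to noon on top, with dusk and spring tied at the fraction 0.600 of noon's yield. For autumn the outlet ligand is unknown by hand, so N stays open there.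

The forecast names noon, with 16.5% for dusk, 18.2% for autumn, 17% for spring and 23.8% for noon: “Charging everything at once wins because the starting complex meets the most incoming ligand before it can fall into the dormant pool”. Its dusk-to-noon ratio, 0.693, is above my 0.600.

The simulation gives 15.1% for dusk, 18.3% for autumn, 17.5% for spring and 23.5% for noon, so noon is highest, and the forecast's ranges hold these values.

Scaling noon by N gives 14.1% for the dosed flasks, near dusk, but spring stands 2.4 percentage points above dusk, so one number does not give the tie. N counts forward exposure, and part of what it misses is the way back: in noon, without the return of leaving ligand and complex with two exchanged to complex with one exchanged and incoming ligand, the yield stands at 33.9% rather than 23.5%, a part worth 10 points. For dusk with 1.50 equiv of ligand, N falls to 0.419, which scales to 9.06%. The computed result is lower, 6.93%.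

The constants are those of an exercise.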